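# Proposed synthesis of 3,5-dihydroxy-7,8,3',4',5'-pentamethoxyflavone (18) by Claisen folding of a methoxylated triketo ester

## Analysis of the target

Compound 18 is a flavonol: a 4H-chromen-4-one (rings A and C) with a 3,4,5-trimethoxyphenyl group (ring B) on C2 and a hydroxyl on C3. Ring A is pentasubstituted: a free hydroxyl on C5, methoxyls on C7 and C8, the ring oxygen O1 on C8a and the carbonyl carbon C4 on C4a, so that only C6 carries hydrogen. The molecule is flat and achiral, with no stereocenter, so the whole problem is one of regiochemistry. The sensitive parts are the 3-hydroxy-4-pyranone unit, an easily oxidised and metal-binding enol, and the C5 hydroxyl, which is hydrogen-bonded to the C4 carbonyl and must end up as the only free phenol beside five aryl methyl ethers; in hot protic acid a 5,7,8-oxygenated flavone can also isomerise to the 5,6,7-pattern by opening and reclosure of ring C (Wessely–Moser rearrangement). The synthesis is hard because four different oxygen functions (O1, free O5, methylated O7 and O8) must be placed around one benzene ring without ambiguity, and because the C3 oxygen must be brought in without diverting ring closure to a five-membered benzofuranone. The route rests on one feature of ring A: the oxygens on C5, C7 and C8a stand on alternate carbons, with the acyl carbon C4 attached to C4a between two of them, which is the pattern of an acylphloroglucinol, and the C8 methoxyl is one extra substituent between two of these oxygens. Such a ring is the folded form of a linear 3,5,7-triketo ester in which C4a is a doubly activated methylene, C8a the ester carbon and C8 a methoxylated methine, and the same chain already contains C4, C3, C2 and ring B as a cinnamoyl end group.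

## Retrosynthetic reasoning

**18 to 17.** The last bond cut is the O–CH3 bond at C5. Of the six methoxyls of 17 only this one lies peri to the C4 carbonyl, so a Lewis acid can sit between the two oxygens and the methyl group can be removed selectively. Carrying O5 as a methyl ether saves a separate protecting group. The forward step has to spare the crowded methoxyls on C8 and C4'.

**17 to 15.** The C3–O bond is cut next, back to flavone 15. Forming ring C and the C3–OH bond together from chalcone 13 with alkaline peroxide (Algar–Flynn–Oyamada reaction) was considered and set aside: a substituent at the 6' position of a 2'-hydroxychalcone, here the future C5 methoxyl, turns that reaction toward five-membered benzofuranone closure. Oxygen transfer to the C2=C3 bond of a finished pyranone cannot go that way. The forward step must oxidise an electron-poor double bond in the presence of two electron-rich arenes.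

**15 to 13.** Ring C is opened at O1–C2 and the C2=C3 unsaturation is removed, which leads to the 2'-hydroxychalcone 13. This cut keeps the C6–C3–C6 skeleton whole and reduces the regiochemistry of ring A to one question: which of the two oxygens ortho to the ketone is free. In 13 only the hydroxyl beside the C8 methoxyl is free, so closure can give only the 5,7,8-pattern.

**13 to 12.** The O–CH3 bonds at the future O7 and O5 are cut, giving the trihydroxychalcone 12. The forward methylation has to leave exactly one hydroxyl, the one flanked by the methoxyl and the ketone. It relies on the higher acidity of the para hydroxyl and on the stronger hydrogen bond of the buttressed ortho hydroxyl.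

**12 to 11.** Ring A is opened at C4a–C8a. The chain of 11 maps on the flavone as C1 = C8a, C2 = C8, C3 = C7, C4 = C6, C5 = C5, C6 = C4a, C7 = C4, C8 = C3 and C9 = C2. This cut is preferred to any other in ring A because it is the only one that produces an unbranched chain with all six ring carbons in the right oxidation state and with the cinnamoyl group and ring B already attached. The forward reaction is an intramolecular Claisen condensation of the C6 methylene onto the C1 ester, promoted by a chelating magnesium alkoxide, followed by enolisation to the arene. The C8 methoxyl is carried in as the C2 substituent, so ring A needs no later C–H oxidation.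

**11 to 10 to 8.** The methyl ester is traced to the acid 10, and the C1–C2 bond is then cut, removing C1 as a one-carbon electrophile and leaving triketone 8. Bringing C1 and C2 in together as a malonate-type diester was examined and rejected: its doubly activated C–H would protonate the strongly basic terminal carbanion of 7 faster than its ester would be attacked. Carboxylation of the trianion of 8 has no such conflict, because the only carbon that can take the third negative charge is the methoxy-bearing terminus.

**8 to 5 and 6.** The C2–C3 bond of 8 is cut between the terminal carbon of the diketone 5 and the ester carbon of 6. Forward, the dianion 7 of 5 is acylated at its terminal carbon. Building block 6 supplies the future C8 with its methoxyl and the future C7 with its oxygen.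

**5 to 1 and 2.** The styryl C=C bond is cut by a retro-aldol condensation to the aldehyde 1 and the diketone 2. The forward reaction must take place at a methyl group of 2 and not at its central methylene, which is what boron chelation of the diketone achieves.

## Alternatives that were turned down

**Alternative 1:** Ring C is cut at C3–C4 and at C2=C3, so that C3 with its oxygen becomes a one-carbon linchpin between two carbonyl groups.

- Forward key step: 3,4,6-trimethoxy-2-[(3,4,5-trimethoxybenzoyl)oxy]benzoyl chloride A1 would be C-acylated by (benzyloxymethylene)triphenylphosphorane A2. The keto ylide so formed would olefinate the neighbouring aryl ester carbonyl in an intramolecular Wittig reaction, closing ring C as the 3-benzyloxyflavone A3. Hydrogenolysis of the benzyl ether and removal of the C5 methyl group would finish.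
- For: the C3 oxygen arrives with the linchpin, rings A and B are joined by a simple esterification, and no oxidation of a finished flavone and no choice between five- and six-membered closure arises.
- Against: A2 is a non-stabilised α-alkoxy ylide that must be made and used cold. Two equivalents are consumed, because the acylated ylide is deprotonated by a second molecule of A2, and O-acylation competes. The acylated ylide is then a weak nucleophile that has to attack a hindered, electron-rich aryl ester. A1 carries an acyl chloride and an aryl ester on neighbouring carbons and is prone to acyl transfer. The pentasubstituted benzoic acid behind A1 must be made by aromatic substitution, so the regiochemical problem of ring A is only moved to an earlier stage.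
- Comparison: on the C3 oxygen this alternative is stronger than the chosen route, which needs a separate oxidation (step 8). The chosen route offers instead a ring A whose substitution pattern is written into an open chain made from three cheap components, with no polysubstituted arene to prepare.

**Alternative 2:** Ring A is cut at C4a–C5, C5–C6 and C8–C8a, back to a four-carbon and a two-carbon piece.

- Forward key step: 2,3-dimethoxycyclobut-2-en-1-one A4 would be heated with the siloxyalkyne A5, triisopropyl{[(2-methyl-1,3-dioxolan-2-yl)ethynyl]oxy}silane. Four-electron ring opening of A4, [2+2] addition to A5, a second four-electron opening and a six-electron closure (Danheiser benzannulation) would give phenol A6, in which the C5 oxygen is a free hydroxyl, the C8a oxygen a silyl ether and C4 a masked acetyl group.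
- For: every oxygen of ring A is distinguished by construction. The differentiation of O5 from the C8a oxygen, which the chosen route has to win through relative alkylation rates in step 6, is here given by the structure, and on this point the alternative is clearly stronger.
- Against: A4 and A5 are each several steps from commercial materials, and A5 is sensitive to acid and moisture. The electron-rich ketene intermediate can dimerise, and the arene formed is hexasubstituted and crowded. Above all the key step delivers only ring A, so protection of O5, unmasking of the ketone and of the C8a oxygen, aldol condensation with the ring B aldehyde, closure of ring C, the C3 oxidation and a final deprotection all still follow.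
- Comparison: this is by far the longest path. The chosen route forms ring A with C4, C3, C2 and ring B already attached, and pays for this with one regioselective methylation.

**Alternative 3:** Ring C is cut at C4a–C4, C4–C3 and O1–C2, with the C4 carbonyl carbon taken from the gas phase.

- Forward key step: 2-iodo-3,5,6-trimethoxyphenol A7 and 5-ethynyl-1,2,3-trimethoxybenzene A8 would be joined in a carbonylative Sonogashira coupling with PdCl2(PPh3)2 in Et2NH. The phenol oxygen would then add to the alkynone in the same flask to give flavone A9, which is the same substance as 15.
- For: it is the most convergent of all. Two aryl pieces and one carbon give the flavone in a single operation, the ring A pattern is fixed in A7, and the end game would be that of steps 8 and 9. In step count it is shorter than the chosen route, and this has to be conceded.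
- Against: A7 is not a commercial compound, and its preparation needs an iodination that must choose between two activated ring positions, again an aromatic regiochemistry problem. Oxidative addition of zerovalent palladium into an electron-rich aryl iodide flanked by two ortho oxygen substituents is slow. The closing oxygen addition can go 5-exo to a benzofuranone instead of 6-endo to the pyranone. A toxic gas under pressure is needed.
- Comparison: the chosen route has more steps but uses only bulk starting materials, and it fixes the position of the C8 methoxyl by the choice of building block 6 and not by substitution on an arene.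

Key step: step 5

Remark on the chemistry: the 1,3-dicarbonyl compounds 5, 8, 10 and 11 are mixtures of rapidly interconverting keto and enol forms, of which one is drawn for each; C2 of 10 (keto form), C2 of 14 and the epoxide carbons of 16 are racemic, and for 16 one enantiomer of the only possible cis-fused form is drawn.

## Route

Step 1
Reactants: 1 3,4,5-trimethoxybenzaldehyde; 2 acetylacetone (pentane-2,4-dione)
Product: 5 (E)-6-(3,4,5-trimethoxyphenyl)hex-5-ene-2,4-dione, via boron chelate of acetylacetone 3 (not isolated), via boron chelate of the styryl diketone 4 (not isolated)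
Conditions: 2 (3 equiv), B2O3, EtOAc, 75 °C; then 1, B(OBu)3, n-BuNH2 (cat.), 75 °C; then 0.5 M aq HCl, 60 °C
Reagents that add atoms: none
Why: Boron-templated aldol condensation: chelation of 2 as its boron diketonate masks the central methylene against Knoevenagel condensation, so the amine-catalysed aldol reaction takes place at a terminal methyl group and dehydration gives the E styryl ketone. The excess of 2 holds back a second condensation, and dilute acid hydrolyses the chelate 4.

Step 2
Reactants: 5 (E)-6-(3,4,5-trimethoxyphenyl)hex-5-ene-2,4-dione; 6 methyl 2-methoxyacetate
Product: 8 (E)-1-methoxy-8-(3,4,5-trimethoxyphenyl)oct-7-ene-2,4,6-trione, via dilithium dienolate of the styryl diketone 7 (not isolated)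
Conditions: 5 (2 equiv), LiN(i-Pr)2 (4 equiv), THF, −78 to 0 °C; then 6 (1 equiv), 0 °C to rt; cold 1 M aq HCl; unreacted 5 recovered
Reagents that add atoms: none
Why: Claisen-type acylation of a 1,3-diketone dianion by an ester: the last-formed terminal carbanion of 7 is its most nucleophilic site and adds to the ester carbonyl of 6, an aliphatic ester of the kind known to acylate such dianions faster than it is enolised. The second equivalent of 7 takes up the acidic proton of the new triketone, and the 5 so regenerated is recovered.

Step 3
Reactants: 8 (E)-1-methoxy-8-(3,4,5-trimethoxyphenyl)oct-7-ene-2,4,6-trione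
Product: 10 (E)-2-methoxy-3,5,7-trioxo-9-(3,4,5-trimethoxyphenyl)non-8-enoic acid, via trilithium trienolate of the triketone 9 (not isolated)
Conditions: LiN(i-Pr)2 (3.2 equiv), THF, −78 to 0 °C; CO2 (excess), −78 °C; cold 1 M aq HCl, extraction at 0 °C
Reagents that add atoms: carbon dioxide, O=C=O
Why: Carboxylation of a triketone trianion: the third deprotonation can only take place at the methoxy-bearing terminal carbon, since the other end of the chain is the styryl group, and only this most basic carbanion is trapped by CO2, while the two diketonate sites are not carboxylated. The β-keto acid 10 is kept cold because warming would decarboxylate it back to 8.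

Step 4
Reactants: 10 (E)-2-methoxy-3,5,7-trioxo-9-(3,4,5-trimethoxyphenyl)non-8-enoic acid
Product: 11 methyl (E)-2-methoxy-3,5,7-trioxo-9-(3,4,5-trimethoxyphenyl)non-8-enoate
Conditions: CH2N2 (1.0 equiv), Et2O, −10 °C, short contact time
Reagents that add atoms: diazomethane, C=[N+]=[N-]
Why: Esterification of a carboxylic acid with diazomethane: the carboxyl proton is by far the most acidic in 10, so one equivalent at low temperature should methylate it before the enolic hydroxyls react. No base or heat is involved that could start decarboxylation or cyclisation.

Step 5
Reactants: 11 methyl (E)-2-methoxy-3,5,7-trioxo-9-(3,4,5-trimethoxyphenyl)non-8-enoate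
Product: 12 (E)-1-(2,4,6-trihydroxy-3-methoxyphenyl)-3-(3,4,5-trimethoxyphenyl)prop-2-en-1-one
Conditions: Mg(OMe)2 (5 equiv), MeOH, argon, 25 to 50 °C; then cold 1 M aq HCl to pH 3, extraction at 0 °C
Reagents that add atoms: none
Why: Mg(OMe)2 deprotonates the acidic positions and holds the chain folded as a magnesium chelate; the enolate carbon C6 of the chain (future C4a), flanked by the C5 and C7 carbonyls, adds to the C1 ester carbonyl (future C8a), and the tetrahedral intermediate expels methoxide. The 2-acylcyclohexane-1,3,5-trione formed enolises to the phloroglucinol, which makes C4a–C8a bond formation irreversible and the thermodynamic sink of the system. The closest known reaction type is the biomimetic Claisen (Dieckmann-type) cyclisation of 3,5,7-triketo esters to acylphloroglucinols under alkoxide bases. Ring A closes in the 6-exo-trig mode, the enolate carbon attacking the ester carbon with the carbonyl oxygen outside the ring. No stereocenter is formed, and the E double bond is carried through unchanged; it should be shielded from conjugate addition because its carbonyl is part of the chelated diketonate. The selectivity needed is Claisen folding over aldol folding and over lactonisation: the aldol nucleophile would be C2, which carries the methoxyl, so its adduct with the C7 carbonyl would hold a quaternary carbon, could not dehydrate to an arene and should revert, while a pyranone formed by O-acylation is reopened by methoxide. The methoxyl on C2 also raises the electrophilicity of the ester carbonyl inductively. Cold acidic work-up is used so that 12 does not close to a flavanone through one of its ortho hydroxyls.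

Step 6
Reactants: 12 (E)-1-(2,4,6-trihydroxy-3-methoxyphenyl)-3-(3,4,5-trimethoxyphenyl)prop-2-en-1-one
Product: 13 (E)-1-(2-hydroxy-3,4,6-trimethoxyphenyl)-3-(3,4,5-trimethoxyphenyl)prop-2-en-1-one
Conditions: Me2SO4 (2.1 equiv), K2CO3 (3 equiv), acetone, rt to reflux
Reagents that add atoms: dimethyl sulfate, COS(=O)(=O)OC
Why: Regioselective phenol O-alkylation: the hydroxyl para to the ketone (future O7) is the most acidic and should react first, the ortho hydroxyl next to C–H (future O5) second, while the hydroxyl beside the methoxyl is pressed into the hydrogen bond with the carbonyl and should stay free. Any flavanone formed from 12 under the base reopens and is drawn into the same product.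

Step 7
Reactants: 13 (E)-1-(2-hydroxy-3,4,6-trimethoxyphenyl)-3-(3,4,5-trimethoxyphenyl)prop-2-en-1-one
Product: 15 5,7,8-trimethoxy-2-(3,4,5-trimethoxyphenyl)-4H-chromen-4-one, via racemic flavanone 14 (not isolated)
Conditions: I2 (0.1 equiv), DMSO, 130 °C; aq Na2S2O3 work-up
Reagents that add atoms: none
Why: Iodine-catalysed oxidative cyclisation of a 2'-hydroxychalcone in DMSO: the single free phenol adds to the enone (6-endo-trig oxa-Michael addition) to give 14, which is iodinated at C3 and loses HI, DMSO reoxidising the iodide. Because only one hydroxyl is free, O1 can only be the oxygen next to C8.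

Step 8
Reactants: 15 5,7,8-trimethoxy-2-(3,4,5-trimethoxyphenyl)-4H-chromen-4-one
Product: 17 3-hydroxy-5,7,8-trimethoxy-2-(3,4,5-trimethoxyphenyl)-4H-chromen-4-one, via flavone 2,3-epoxide 16 (not isolated)
Conditions: dimethyldioxirane (3 equiv, in acetone), CH2Cl2, 0 °C to rt; then TsOH·H2O (cat.), CH2Cl2, rt
Reagents that add atoms: dimethyldioxirane, CC1(C)OO1
Why: Epoxidation of the flavone C2=C3 bond with a dioxirane and acid-catalysed epoxide opening: 16 opens at C2 to a cation stabilised by O1 and ring B, and loss of the C3 proton gives the 3-hydroxyflavone. The neutral oxidant works on the closed pyranone, so the benzofuranone pathway that alkaline peroxide opens for 6'-substituted chalcones cannot occur.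

Step 9
Reactants: 17 3-hydroxy-5,7,8-trimethoxy-2-(3,4,5-trimethoxyphenyl)-4H-chromen-4-one
Product: 18 3,5-dihydroxy-7,8-dimethoxy-2-(3,4,5-trimethoxyphenyl)-4H-chromen-4-one (3,5-dihydroxy-7,8,3',4',5'-pentamethoxyflavone)
Conditions: BCl3 (3 equiv), CH2Cl2, −78 to 0 °C; then H2O, 1 M aq HCl
Reagents that add atoms: none
Why: Chelation-controlled aryl methyl ether cleavage: BCl3 binds between the C4 carbonyl oxygen and the C5 methoxyl in a six-membered chelate, so chloride should remove this methyl group at low temperature, while the five methoxyls without a neighbouring carbonyl are kept. Aqueous acid then frees the phenol.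

## Compound list

1 | 3,4,5-trimethoxybenzaldehyde | COc1cc(C=O)cc(OC)c1OC | starting material
2 | acetylacetone (pentane-2,4-dione) | CC(=O)CC(C)=O | starting material
3 | 2,2-dibutoxy-4,6-dimethyl-1,3,2-dioxaborinine (boron chelate of acetylacetone, butoxy ligands drawn as the simplest defined form; not isolated) | CCCCO[B-]1(OCCCC)OC(C)=CC(C)=[O+]1 | intermediate
4 | 2,2-dibutoxy-4-methyl-6-[(E)-2-(3,4,5-trimethoxyphenyl)ethenyl]-1,3,2-dioxaborinine (boron chelate of the styryl diketone; not isolated) | CCCCO[B-]1(OCCCC)OC(C)=CC(/C=C/c2cc(OC)c(OC)c(OC)c2)=[O+]1 | intermediate
5 | (E)-6-(3,4,5-trimethoxyphenyl)hex-5-ene-2,4-dione | CC(=O)CC(=O)/C=C/c1cc(OC)c(OC)c(OC)c1 | intermediate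
6 | methyl 2-methoxyacetate | COCC(=O)OC | starting material
7 | dilithium (E)-6-(3,4,5-trimethoxyphenyl)hexa-1,3,5-triene-2,4-diolate (dianion of 5, enolate geometry not defined; not isolated) | [Li+].[Li+].C=C([O-])C=C([O-])/C=C/c1cc(OC)c(OC)c(OC)c1 | intermediate
8 | (E)-1-methoxy-8-(3,4,5-trimethoxyphenyl)oct-7-ene-2,4,6-trione | COCC(=O)CC(=O)CC(=O)/C=C/c1cc(OC)c(OC)c(OC)c1 | intermediate
9 | trilithium (7E)-1-methoxy-8-(3,4,5-trimethoxyphenyl)octa-1,3,5,7-tetraene-2,4,6-triolate (trianion of 8, enolate geometry not defined; not isolated) | [Li+].[Li+].[Li+].COC=C([O-])C=C([O-])C=C([O-])/C=C/c1cc(OC)c(OC)c(OC)c1 | intermediate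
10 | (E)-2-methoxy-3,5,7-trioxo-9-(3,4,5-trimethoxyphenyl)non-8-enoic acid (racemic at the enolisable C2) | COC(C(=O)O)C(=O)CC(=O)CC(=O)/C=C/c1cc(OC)c(OC)c(OC)c1 | intermediate
11 | methyl (E)-2-methoxy-3,5,7-trioxo-9-(3,4,5-trimethoxyphenyl)non-8-enoate (chelated 2,3-enol form drawn) | COC(=O)/C(OC)=C(\O)CC(=O)CC(=O)/C=C/c1cc(OC)c(OC)c(OC)c1 | intermediate
12 | (E)-1-(2,4,6-trihydroxy-3-methoxyphenyl)-3-(3,4,5-trimethoxyphenyl)prop-2-en-1-one | COc1c(O)cc(O)c(C(=O)/C=C/c2cc(OC)c(OC)c(OC)c2)c1O | intermediate
13 | (E)-1-(2-hydroxy-3,4,6-trimethoxyphenyl)-3-(3,4,5-trimethoxyphenyl)prop-2-en-1-one | COc1cc(OC)c(C(=O)/C=C/c2cc(OC)c(OC)c(OC)c2)c(O)c1OC | intermediate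
14 | 5,7,8-trimethoxy-2-(3,4,5-trimethoxyphenyl)chroman-4-one (racemic; not isolated) | COc1cc(C2CC(=O)c3c(OC)cc(OC)c(OC)c3O2)cc(OC)c1OC | intermediate
15 | 5,7,8-trimethoxy-2-(3,4,5-trimethoxyphenyl)-4H-chromen-4-one | COc1cc(-c2cc(=O)c3c(OC)cc(OC)c(OC)c3o2)cc(OC)c1OC | intermediate
16 | 3,4,6-trimethoxy-1a-(3,4,5-trimethoxyphenyl)-1a,7a-dihydro-7H-oxireno[2,3-b]chromen-7-one (2,3-epoxide of 15, racemic, cis-fused; not isolated) | O=C1c2c(OC)cc(OC)c(OC)c2O[C@@]2(c3cc(OC)c(OC)c(OC)c3)O[C@@H]12 | intermediate
17 | 3-hydroxy-5,7,8-trimethoxy-2-(3,4,5-trimethoxyphenyl)-4H-chromen-4-one | COc1cc(-c2oc3c(OC)c(OC)cc(OC)c3c(=O)c2O)cc(OC)c1OC | intermediate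
18 | 3,5-dihydroxy-7,8-dimethoxy-2-(3,4,5-trimethoxyphenyl)-4H-chromen-4-one | COc1cc(-c2oc3c(OC)c(OC)cc(O)c3c(=O)c2O)cc(OC)c1OC | target

## Step count and least certain steps

Total step count: 9. Longest linear sequence: 9 steps, from 1 to 18; 2 and 6 are purchased and enter this single line.

**Step 5 (key step).** Under Mg(OMe)2 the C2 position, which lies between the ester and a ketone, is enolised as well, and this lowers the electrophilicity of the ester carbonyl that has to be attacked. Ring closure may then be slower than cleavage of the chain by methoxide at one of the ketones (retro-Claisen fragmentation) or than O-acylation to a pyranone. A second weak point is the work-up, where closure of the product onto its own enone through either ortho hydroxyl can start as soon as the solution is near neutral. Fallback: set out from 1 and condense it with commercially available 1-(2-hydroxy-3,4,6-trimethoxyphenyl)ethan-1-one F1 under Claisen–Schmidt conditions (KOH, EtOH, rt). This gives the dimethylated chalcone directly and returns to the route at 13, with ring A then taken from an arene instead of being folded from the chain.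

**Step 3.** The third deprotonation has to take place at a carbon that bears a methoxyl and lies next to an already doubly charged enolate system. Incomplete trianion formation would return 8, and the β-keto acid can lose CO2 during isolation. Fallback: set out from 5 and convert it (Me3SiCl, Et3N; then LiN(i-Pr)2, Me3SiCl) into (5E)-2,4-bis(trimethylsilyloxy)-6-(3,4,5-trimethoxyphenyl)hexa-1,3,5-triene F2. Acylate this neutral dienol ether at its terminal carbon with methyl 3-chloro-2-methoxy-3-oxopropanoate F3 (CH2Cl2, −78 °C to rt, aqueous work-up). Because the nucleophile is not basic, the acidic C–H of F3 does no harm. The sequence replaces steps 2 to 4 and returns to the route at 11.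

**Step 6.** Alkylation may take place at the wrong ortho hydroxyl, which would lead to the 5,6,7-oxygenated series, or at all three hydroxyls, since the discrimination between the two ortho positions rests only on hydrogen bonding and steric crowding. Fallback: set out from 12 and methylate exhaustively (MeI in excess, K2CO3, DMF) to (E)-1-(2,3,4,6-tetramethoxyphenyl)-3-(3,4,5-trimethoxyphenyl)prop-2-en-1-one F4. Then remove the most congested ortho methoxyl, the one between the ketone and a second methoxyl, with one equivalent of BCl3 at −78 °C. The selection is then made by strain-assisted, chelation-controlled ether cleavage instead of by alkylation rates, and the route is rejoined at 13.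

**Step 8.** The C2=C3 bond of a flavone is electron-poor and reacts slowly with dimethyldioxirane, so oxidation of the two electron-rich trimethoxyarene rings may overtake epoxidation during the long reaction time. Fallback: set out from 15, deprotonate C3 with LiN(i-Pr)2 in THF at −78 °C, and trap with B(OMe)3 to give dimethyl [5,7,8-trimethoxy-4-oxo-2-(3,4,5-trimethoxyphenyl)-4H-chromen-3-yl]boronate F5. Oxidise the C–B bond with H2O2 in AcOH. This returns to the route at 17.

**Step 9.** Further methyl groups may be lost, above all the central C4' methoxyl of ring B and the C8 methoxyl, both of which are twisted out of the ring plane and therefore more basic than ordinary aryl methyl ethers. Fallback: set out from 12 and carry O5 as a benzyl ether.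
- One equivalent of Me2SO4 (K2CO3, acetone, rt) should methylate only the para hydroxyl, giving (E)-1-(2,6-dihydroxy-3,4-dimethoxyphenyl)-3-(3,4,5-trimethoxyphenyl)prop-2-en-1-one F6.
- BnBr (1.05 equiv, K2CO3, acetone) should alkylate the less hindered ortho hydroxyl, giving (E)-1-[6-(benzyloxy)-2-hydroxy-3,4-dimethoxyphenyl]-3-(3,4,5-trimethoxyphenyl)prop-2-en-1-one F7.
- I2 (cat.) in DMSO at 110 °C closes ring C to 5-(benzyloxy)-7,8-dimethoxy-2-(3,4,5-trimethoxyphenyl)-4H-chromen-4-one F8.
- Dimethyldioxirane followed by TsOH gives 5-(benzyloxy)-3-hydroxy-7,8-dimethoxy-2-(3,4,5-trimethoxyphenyl)-4H-chromen-4-one F9.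
- Hydrogenolysis (H2, Pd/C, EtOAc) removes the benzyl group without any Lewis acid and returns to the route at 18.

## Further compounds

F1 | step 5 | 1-(2-hydroxy-3,4,6-trimethoxyphenyl)ethan-1-one | CC(=O)c1c(OC)cc(OC)c(OC)c1O
F2 | step 3 | (5E)-2,4-bis(trimethylsilyloxy)-6-(3,4,5-trimethoxyphenyl)hexa-1,3,5-triene | C=C(O[Si](C)(C)C)C=C(O[Si](C)(C)C)/C=C/c1cc(OC)c(OC)c(OC)c1
F3 | step 3 | methyl 3-chloro-2-methoxy-3-oxopropanoate (racemic) | COC(C(=O)Cl)C(=O)OC
F4 | step 6 | (E)-1-(2,3,4,6-tetramethoxyphenyl)-3-(3,4,5-trimethoxyphenyl)prop-2-en-1-one | COc1cc(OC)c(C(=O)/C=C/c2cc(OC)c(OC)c(OC)c2)c(OC)c1OC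
F5 | step 8 | dimethyl [5,7,8-trimethoxy-4-oxo-2-(3,4,5-trimethoxyphenyl)-4H-chromen-3-yl]boronate | COB(OC)c1c(-c2cc(OC)c(OC)c(OC)c2)oc2c(OC)c(OC)cc(OC)c2c1=O
F6 | step 9 | (E)-1-(2,6-dihydroxy-3,4-dimethoxyphenyl)-3-(3,4,5-trimethoxyphenyl)prop-2-en-1-one | COc1cc(O)c(C(=O)/C=C/c2cc(OC)c(OC)c(OC)c2)c(O)c1OC
F7 | step 9 | (E)-1-[6-(benzyloxy)-2-hydroxy-3,4-dimethoxyphenyl]-3-(3,4,5-trimethoxyphenyl)prop-2-en-1-one | COc1cc(OCc2ccccc2)c(C(=O)/C=C/c2cc(OC)c(OC)c(OC)c2)c(O)c1OC
F8 | step 9 | 5-(benzyloxy)-7,8-dimethoxy-2-(3,4,5-trimethoxyphenyl)-4H-chromen-4-one | COc1cc(-c2cc(=O)c3c(OCc4ccccc4)cc(OC)c(OC)c3o2)cc(OC)c1OC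
F9 | step 9 | 5-(benzyloxy)-3-hydroxy-7,8-dimethoxy-2-(3,4,5-trimethoxyphenyl)-4H-chromen-4-one | COc1cc(-c2oc3c(OC)c(OC)cc(OCc4ccccc4)c3c(=O)c2O)cc(OC)c1OC
A1 | alternative 1 | 3,4,6-trimethoxy-2-[(3,4,5-trimethoxybenzoyl)oxy]benzoyl chloride | COc1cc(OC)c(C(=O)Cl)c(OC(=O)c2cc(OC)c(OC)c(OC)c2)c1OC
A2 | alternative 1 | (benzyloxymethylene)triphenylphosphorane | C(OCc1ccccc1)=P(c1ccccc1)(c1ccccc1)c1ccccc1
A3 | alternative 1 | 3-(benzyloxy)-5,7,8-trimethoxy-2-(3,4,5-trimethoxyphenyl)-4H-chromen-4-one | COc1cc(-c2oc3c(OC)c(OC)cc(OC)c3c(=O)c2OCc2ccccc2)cc(OC)c1OC
A4 | alternative 2 | 2,3-dimethoxycyclobut-2-en-1-one | COC1=C(OC)C(=O)C1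
A5 | alternative 2 | triisopropyl{[(2-methyl-1,3-dioxolan-2-yl)ethynyl]oxy}silane | CC1(OCCO1)C#CO[Si](C(C)C)(C(C)C)C(C)C
A6 | alternative 2 | 4,5-dimethoxy-2-(2-methyl-1,3-dioxolan-2-yl)-3-(triisopropylsilyloxy)phenol | CC1(OCCO1)c1c(O)cc(OC)c(OC)c1O[Si](C(C)C)(C(C)C)C(C)C
A7 | alternative 3 | 2-iodo-3,5,6-trimethoxyphenol | COc1cc(OC)c(I)c(O)c1OC
A8 | alternative 3 | 5-ethynyl-1,2,3-trimethoxybenzene | C#Cc1cc(OC)c(OC)c(OC)c1
A9 | alternative 3 | 5,7,8-trimethoxy-2-(3,4,5-trimethoxyphenyl)-4H-chromen-4-one | COc1cc(-c2cc(=O)c3c(OC)cc(OC)c(OC)c3o2)cc(OC)c1OC
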